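**Retrosynthetic overview**
- Target ⇐ fluoride removal of one alkyl silyl ether ⇐ Claisen–Schmidt condensation of a C-8 acetyl chroman with 4-hydroxybenzaldehyde (enone made last).
- Chroman O1–C2 bond ⇐ chiral-phosphoric-acid oxa-1,6-cyclisation of the ring A phenol onto a para-quinone methide released from a benzylic alcohol; this closes the ring and sets C-2.
- Benzylic alcohol ⇐ 4-hydroxyphenyl addition to a lactol; lactol ⇐ C4–C4a bond by iminium Friedel–Crafts/hemiacetalisation of a mono-silylated 2,4-dihydroxy-6-methoxyacetophenone with a δ-silyloxy enal (sets C-4).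
- Enal ⇐ cross-metathesis with crotonaldehyde ⇐ Keck allylation (sets the side-chain carbinol) ⇐ Heck arylation of allyl alcohol.
- Ring order: a temporary lactol ring (closed in step 6, reopened in step 7), then the pyran ring of the chroman (step 8); the three benzene rings are bought.

Assumption: tert-butyl(4-iodophenoxy)dimethylsilane and 1-(2,4-dihydroxy-6-methoxyphenyl)ethanone are bought as such; TBS = tert-butyldimethylsilyl, TBSO = its ether.

Note on descriptors: the spatial arrangement at chroman C-4 is the same from step 6 to the target. Its CIP label changes (S in 12/13, R in 15–21, S in 22) only because the priorities of the two CH2 arms change with the O-substituents.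

**Step 1**
Reactants: 1 tert-butyl(4-iodophenoxy)dimethylsilane; 2 prop-2-en-1-ol
Product: 4 3-[4-(TBSO)phenyl]propanal, via enol tautomer 3 (not isolated)
Conditions: Pd(OAc)2 (2 mol%), Bu4NCl, NaHCO3, DMF, 45 °C
Reagents that add atoms: none
Why: Heck arylation of allyl alcohol (Jeffery conditions), in which β-hydride elimination toward the carbinol carbon gives the enol that tautomerises to the saturated aldehyde; no stereocentre is formed.

**Step 2**
Reactants: 4 3-[4-(TBSO)phenyl]propanal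
Product: 6 (3R)-1-[4-(TBSO)phenyl]hex-5-en-3-ol, via tributylstannyl ether 5 (not isolated)
Conditions: allylSnBu3, (S)-BINOL (10 mol%), Ti(OiPr)4 (10 mol%), 4 Å MS, CH2Cl2, −20 °C; aq NaHCO3
Reagents that add atoms: allyltributylstannane, C=CC[Sn](CCCC)(CCCC)CCCC
Why: Keck asymmetric allylation, in which the complex formed from Ti(OiPr)4 and (S)-BINOL directs allyl transfer to one aldehyde face (same facial sense that gives (S)-1-phenylbut-3-en-1-ol from benzaldehyde; the label is R here because the allyl arm outranks the arylethyl arm), setting the side-chain carbinol.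

**Step 3**
Reactants: 6 (3R)-1-[4-(TBSO)phenyl]hex-5-en-3-ol
Product: 7 tert-butyl{4-[(3R)-3-(TBSO)hex-5-en-1-yl]phenoxy}dimethylsilane
Conditions: TBSCl, imidazole, DMF, rt
Reagents that add atoms: tert-butyldimethylsilyl chloride, CC(C)(C)[Si](C)(C)Cl
Why: Standard silylation; the silyl ether is a poor leaving group (no elimination under amine catalysis in step 6) and keeps this oxygen from competing as a nucleophile in step 8.

**Step 4**
Reactants: 7 tert-butyl{4-[(3R)-3-(TBSO)hex-5-en-1-yl]phenoxy}dimethylsilane; 8 (E)-but-2-enal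
Product: 9 (2E,5R)-5-(TBSO)-7-[4-(TBSO)phenyl]hept-2-enal
Conditions: second-generation Grubbs catalyst RuCl2(=CHPh)(PCy3)(H2IMes) (3 mol%), 8 (5 equiv), CH2Cl2, 40 °C
Reagents that add atoms: none
Why: Olefin cross-metathesis of a terminal alkene with crotonaldehyde is E-selective and driven by loss of propene; the carbinol centre is remote and untouched.

**Step 5**
Reactants: 10 1-(2,4-dihydroxy-6-methoxyphenyl)ethanone
Product: 11 1-[4-(TBSO)-2-hydroxy-6-methoxyphenyl]ethanone
Conditions: TBSCl (1.05 equiv), imidazole, CH2Cl2, 0 °C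
Reagents that add atoms: tert-butyldimethylsilyl chloride, CC(C)(C)[Si](C)(C)Cl
Why: Selective silylation of the free 4-OH, because the 2-OH is hydrogen-bonded to the acetyl group; this leaves only the oxygen that must become O-1 available later.

**Step 6**
Reactants: 11 1-[4-(TBSO)-2-hydroxy-6-methoxyphenyl]ethanone; 9 (2E,5R)-5-(TBSO)-7-[4-(TBSO)phenyl]hept-2-enal
Product: 13 1-[(4S)-5-(TBSO)-4-{(2R)-2-(TBSO)-4-[4-(TBSO)phenyl]butyl}-2-hydroxy-7-methoxy-3,4-dihydro-2H-chromen-8-yl]ethanone (anomer mixture), via open-chain hydroxy aldehyde 12 (not isolated)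
Conditions: (R)-α,α-diphenylprolinol trimethylsilyl ether (20 mol%), PhCO2H (20 mol%), toluene, 0 °C → rt
Reagents that add atoms: none
Why: Iminium-ion-catalysed Friedel–Crafts alkylation/hemiacetalisation (Jørgensen–Hayashi catalyst): the phenol attacks through C-3, the only position ortho to its free OH, anti to the diphenyl(silyloxy)methyl group of the E-iminium ion, which sets C-4 as S (the S catalyst gives the opposite sense, as in the known malonate and nitromethane additions), and the adduct is trapped as the lactol.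

**Step 7**
Reactants: 13 the lactol from step 6; 14 (4-hydroxyphenyl)boronic acid
Product: 15 1-[4-(TBSO)-2-hydroxy-3-{(3R,5R)-5-(TBSO)-1-hydroxy-1-(4-hydroxyphenyl)-7-[4-(TBSO)phenyl]heptan-3-yl}-6-methoxyphenyl]ethanone (C-1 epimer mixture)
Conditions: Rh(acac)(coe)2 (3 mol%), t-Bu3P (3 mol%), 14 (3 equiv), DME/H2O 3:1, 50 °C
Reagents that add atoms: none
Why: Miyaura-type rhodium-catalysed 1,2-addition of the arylboronic acid to the aldehyde carbon of the lactol, which reacts through the small equilibrium share of its ring-chain tautomer (the hydroxy aldehyde 12 of step 6); the hydrogen-bonded, di-ortho-substituted acetyl group and the silyl ethers do not react, and the new carbinol centre is deliberately left unselective because step 8 passes through a planar intermediate.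

**Step 8**
Reactants: 15 the benzylic alcohol from step 7 (both C-1 epimers)
Product: 17 1-[(2R,4R)-5-(TBSO)-4-{(2R)-2-(TBSO)-4-[4-(TBSO)phenyl]butyl}-2-(4-hydroxyphenyl)-7-methoxy-3,4-dihydro-2H-chromen-8-yl]ethanone, via para-quinone methide 16 (not isolated)
Conditions: TRIP [3,3'-bis(2,4,6-triisopropylphenyl)-1,1'-binaphthyl-2,2'-diyl hydrogen phosphate] (10 mol%, matched enantiomer), 5 Å MS, toluene (0.02 M), 0 °C
Reagents that add atoms: none
Why: Proposed new method: a chiral-phosphoric-acid-catalysed, stereoconvergent dehydrative oxa-1,6-cyclisation. The acid ionises the 4-hydroxybenzyl alcohol to the planar para-quinone methide 16, so both carbinol epimers converge (any 4-hydroxystyrene formed by proton loss re-enters by protonation). The phosphate then bridges the quinone methide oxygen and the acetyl-chelated ring A phenol O–H and delivers that oxygen to the methide carbon through a six-membered chair-like transition state. The C-4 side chain sits pseudoaxial to avoid allylic 1,3-strain with the peri 5-OTBS group while the incipient aryl group sits equatorial, giving the 2,4-trans (2R) ring; the catalyst is expected to reinforce this substrate bias, and the low temperature keeps the ring closure kinetic. No other free O-nucleophile is present (side-chain and second ring A oxygens are silylated). The closest known reactions are phosphoric-acid-catalysed intermolecular 1,6-additions of carbon, sulfur and nitrogen nucleophiles to para-quinone methides generated in situ from 4-hydroxybenzyl alcohols, and achiral acid-mediated flavan closures; an intramolecular phenol addition to an unhindered quinone methide with catalyst-reinforced diastereocontrol is new.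

**Step 9**
Reactants: 17 the acetyl chroman from step 8; 18 4-hydroxybenzaldehyde
Product: 21 (2E)-1-[(2R,4R)-4-{(2R)-2-(TBSO)-4-(4-hydroxyphenyl)butyl}-5-hydroxy-2-(4-hydroxyphenyl)-7-methoxy-3,4-dihydro-2H-chromen-8-yl]-3-(4-hydroxyphenyl)prop-2-en-1-one, via deprotected methyl ketone 19 (not isolated), via aldol adduct 20 (not isolated)
Conditions: KOH (50% aq, excess), 18 (3 equiv), EtOH, rt, argon; aq NH4Cl
Reagents that add atoms: none
Why: Claisen–Schmidt aldol condensation: hydroxide first cleaves the two aryl silyl ethers, the methyl ketone enolate adds to the aldehyde and E1cB loss of water gives the E-enone; no stereocentre bears an acidic hydrogen and the ring A phenoxide disfavours ring opening at C-2.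

**Step 10**
Reactants: 21 the silyl-protected chalcone from step 9
Product: 22 (2E)-1-[(2R,4S)-5-hydroxy-4-[(2R)-2-hydroxy-4-(4-hydroxyphenyl)butyl]-2-(4-hydroxyphenyl)-7-methoxy-3,4-dihydro-2H-chromen-8-yl]-3-(4-hydroxyphenyl)prop-2-en-1-one (target)
Conditions: TBAF/AcOH (1:1, 5 equiv), THF, rt → 40 °C
Reagents that add atoms: none
Why: Fluoride-mediated desilylation of the secondary alkyl silyl ether under acetic-acid buffering leaves the enone, the benzylic aryl ether and all three stereocentres untouched (strong acid is avoided because it could reopen the ring at C-2).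

**Compound list**
1 | tert-butyl(4-iodophenoxy)dimethylsilane | CC(C)(C)[Si](C)(C)Oc1ccc(I)cc1 | starting material
2 | prop-2-en-1-ol (allyl alcohol) | C=CCO | starting material
3 | 3-[4-(TBSO)phenyl]prop-1-en-1-ol (enol, E/Z not defined) | OC=CCc1ccc(O[Si](C)(C)C(C)(C)C)cc1 | intermediate
4 | 3-[4-(TBSO)phenyl]propanal | O=CCCc1ccc(O[Si](C)(C)C(C)(C)C)cc1 | intermediate
5 | tributyl{[(3R)-1-[4-(TBSO)phenyl]hex-5-en-3-yl]oxy}stannane | C=CC[C@H](O[Sn](CCCC)(CCCC)CCCC)CCc1ccc(O[Si](C)(C)C(C)(C)C)cc1 | intermediate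
6 | (3R)-1-[4-(TBSO)phenyl]hex-5-en-3-ol | C=CC[C@H](O)CCc1ccc(O[Si](C)(C)C(C)(C)C)cc1 | intermediate
7 | tert-butyl{4-[(3R)-3-(TBSO)hex-5-en-1-yl]phenoxy}dimethylsilane | C=CC[C@H](O[Si](C)(C)C(C)(C)C)CCc1ccc(O[Si](C)(C)C(C)(C)C)cc1 | intermediate
8 | (E)-but-2-enal (crotonaldehyde) | C/C=C/C=O | starting material
9 | (2E,5R)-5-(TBSO)-7-[4-(TBSO)phenyl]hept-2-enal | O=C/C=C/C[C@H](O[Si](C)(C)C(C)(C)C)CCc1ccc(O[Si](C)(C)C(C)(C)C)cc1 | intermediate
10 | 1-(2,4-dihydroxy-6-methoxyphenyl)ethanone | CC(=O)c1c(O)cc(O)cc1OC | starting material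
11 | 1-[4-(TBSO)-2-hydroxy-6-methoxyphenyl]ethanone | CC(=O)c1c(O)cc(O[Si](C)(C)C(C)(C)C)cc1OC | intermediate
12 | (3S,5R)-3-[3-acetyl-6-(TBSO)-2-hydroxy-4-methoxyphenyl]-5-(TBSO)-7-[4-(TBSO)phenyl]heptanal | COc1cc(O[Si](C)(C)C(C)(C)C)c(c(O)c1C(C)=O)[C@H](CC=O)C[C@H](O[Si](C)(C)C(C)(C)C)CCc1ccc(O[Si](C)(C)C(C)(C)C)cc1 | intermediate
13 | 1-[(4S)-5-(TBSO)-4-{(2R)-2-(TBSO)-4-[4-(TBSO)phenyl]butyl}-2-hydroxy-7-methoxy-3,4-dihydro-2H-chromen-8-yl]ethanone (both anomers at C-2) | COc1cc(O[Si](C)(C)C(C)(C)C)c2c(c1C(C)=O)OC(O)C[C@@H]2C[C@H](O[Si](C)(C)C(C)(C)C)CCc1ccc(O[Si](C)(C)C(C)(C)C)cc1 | intermediate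
14 | (4-hydroxyphenyl)boronic acid | OB(O)c1ccc(O)cc1 | starting material
15 | 1-[4-(TBSO)-2-hydroxy-3-{(3R,5R)-5-(TBSO)-1-hydroxy-1-(4-hydroxyphenyl)-7-[4-(TBSO)phenyl]heptan-3-yl}-6-methoxyphenyl]ethanone (both C-1 epimers) | COc1cc(O[Si](C)(C)C(C)(C)C)c(c(O)c1C(C)=O)[C@H](CC(O)c1ccc(O)cc1)C[C@H](O[Si](C)(C)C(C)(C)C)CCc1ccc(O[Si](C)(C)C(C)(C)C)cc1 | intermediate
16 | 4-{(3R,5R)-3-[3-acetyl-6-(TBSO)-2-hydroxy-4-methoxyphenyl]-5-(TBSO)-7-[4-(TBSO)phenyl]heptylidene}cyclohexa-2,5-dien-1-one | COc1cc(O[Si](C)(C)C(C)(C)C)c(c(O)c1C(C)=O)[C@H](CC=C1C=CC(=O)C=C1)C[C@H](O[Si](C)(C)C(C)(C)C)CCc1ccc(O[Si](C)(C)C(C)(C)C)cc1 | intermediate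
17 | 1-[(2R,4R)-5-(TBSO)-4-{(2R)-2-(TBSO)-4-[4-(TBSO)phenyl]butyl}-2-(4-hydroxyphenyl)-7-methoxy-3,4-dihydro-2H-chromen-8-yl]ethanone (2,4-trans) | COc1cc(O[Si](C)(C)C(C)(C)C)c2c(c1C(C)=O)O[C@@H](c1ccc(O)cc1)C[C@@H]2C[C@H](O[Si](C)(C)C(C)(C)C)CCc1ccc(O[Si](C)(C)C(C)(C)C)cc1 | intermediate
18 | 4-hydroxybenzaldehyde | O=Cc1ccc(O)cc1 | starting material
19 | 1-[(2R,4R)-4-{(2R)-2-(TBSO)-4-(4-hydroxyphenyl)butyl}-5-hydroxy-2-(4-hydroxyphenyl)-7-methoxy-3,4-dihydro-2H-chromen-8-yl]ethanone | COc1cc(O)c2c(c1C(C)=O)O[C@@H](c1ccc(O)cc1)C[C@@H]2C[C@H](O[Si](C)(C)C(C)(C)C)CCc1ccc(O)cc1 | intermediate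
20 | 1-[(2R,4R)-4-{(2R)-2-(TBSO)-4-(4-hydroxyphenyl)butyl}-5-hydroxy-2-(4-hydroxyphenyl)-7-methoxy-3,4-dihydro-2H-chromen-8-yl]-3-hydroxy-3-(4-hydroxyphenyl)propan-1-one (both carbinol epimers) | COc1cc(O)c2c(c1C(=O)CC(O)c1ccc(O)cc1)O[C@@H](c1ccc(O)cc1)C[C@@H]2C[C@H](O[Si](C)(C)C(C)(C)C)CCc1ccc(O)cc1 | intermediate
21 | (2E)-1-[(2R,4R)-4-{(2R)-2-(TBSO)-4-(4-hydroxyphenyl)butyl}-5-hydroxy-2-(4-hydroxyphenyl)-7-methoxy-3,4-dihydro-2H-chromen-8-yl]-3-(4-hydroxyphenyl)prop-2-en-1-one | COc1cc(O)c2c(c1C(=O)/C=C/c1ccc(O)cc1)O[C@@H](c1ccc(O)cc1)C[C@@H]2C[C@H](O[Si](C)(C)C(C)(C)C)CCc1ccc(O)cc1 | intermediate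
22 | (2E)-1-[(2R,4S)-5-hydroxy-4-[(2R)-2-hydroxy-4-(4-hydroxyphenyl)butyl]-2-(4-hydroxyphenyl)-7-methoxy-3,4-dihydro-2H-chromen-8-yl]-3-(4-hydroxyphenyl)prop-2-en-1-one | COc1cc(O)c2c(c1C(=O)/C=C/c1ccc(O)cc1)O[C@@H](c1ccc(O)cc1)C[C@@H]2C[C@H](O)CCc1ccc(O)cc1 | target

**Step count**
Total: 10 steps. Longest linear sequence: 9 (steps 1–4, then 6–10).

**Steps most likely to fail, with fallbacks**

For step 6 the risks are attack at C-5 instead of C-3 and the low nucleophilicity of the hydrogen-bonded acylphenol. The fallback sets out from 11 and 9 and enforces the ortho position through an oxygen tether. Oxidative N-heterocyclic-carbene catalysis (aminoindanol-derived N-mesityl triazolium salt in the enantiomer that gives 4S, K2CO3, 3,3',5,5'-tetra-tert-butyldiphenoquinone, toluene, rt) turns 9 into an α,β-unsaturated acyl azolium. The phenol oxygen of 11 adds to it, and a Coates–Claisen-type [3,3] shift moves the β-carbon onto C-3, giving the 3,4-dihydrocoumarin lactone F1. Half-reduction of F1 with iBu2AlH (1.05 equiv, toluene, −78 °C; the shielded di-ortho-substituted acetyl group is left) comes back to the route at lactol 13.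

For step 7 the risks are slow opening of the lactol and protodeboronation of the boronic acid. The fallback sets out from 13 and uses a stoichiometric, aldehyde-selective organotitanium reagent instead of catalysis. 4-(Trimethylsilyloxy)phenylmagnesium bromide is transmetallated with ClTi(OiPr)3 and added in THF at −40 → 0 °C (ketone and silyl ethers are inert to ArTi(OiPr)3). This gives the aryl trimethylsilyl ether of the carbinol F2, which loses its trimethylsilyl group in the citric-acid work-up and comes back to the route at 15.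

For step 8 (the proposed new step) the risks are poor 2,4-diastereocontrol, slow ionisation, or side reactions of the quinone methide. The fallback uses known chemistry and sets out from 15. The free phenol of the 4-hydroxyphenyl carbinol is silylated selectively (TBSCl 1.05 equiv, imidazole, 0 °C) to the tetrasilyl carbinol F3. MnO2 (CH2Cl2) oxidises the benzylic alcohol to the aryl ketone F4. Corey–Bakshi–Shibata reduction with (R)-2-methyl-CBS-oxazaborolidine and BH3·SMe2 gives the single (1S)-alcohol F5. Intramolecular Mitsunobu etherification (PPh3, DIAD, THF, 0 °C) by the ring A phenol inverts this centre and gives the (2R)-chroman F6. Under the conditions of step 9, F6 loses its three aryl silyl groups and condenses with 18, so this fallback comes back to the route at 21.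

**Further compounds**
F1 | step 6 | (4S)-8-acetyl-5-(TBSO)-4-{(2R)-2-(TBSO)-4-[4-(TBSO)phenyl]butyl}-7-methoxy-3,4-dihydro-2H-chromen-2-one | COc1cc(O[Si](C)(C)C(C)(C)C)c2c(c1C(C)=O)OC(=O)C[C@@H]2C[C@H](O[Si](C)(C)C(C)(C)C)CCc1ccc(O[Si](C)(C)C(C)(C)C)cc1
F2 | step 7 | 1-[4-(TBSO)-2-hydroxy-3-{(3R,5R)-5-(TBSO)-1-hydroxy-7-[4-(TBSO)phenyl]-1-[4-(trimethylsilyloxy)phenyl]heptan-3-yl}-6-methoxyphenyl]ethanone (both C-1 epimers) | COc1cc(O[Si](C)(C)C(C)(C)C)c(c(O)c1C(C)=O)[C@H](CC(O)c1ccc(O[Si](C)(C)C)cc1)C[C@H](O[Si](C)(C)C(C)(C)C)CCc1ccc(O[Si](C)(C)C(C)(C)C)cc1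
F3 | step 8 | 1-[4-(TBSO)-2-hydroxy-3-{(3R,5R)-5-(TBSO)-1-hydroxy-1,7-bis[4-(TBSO)phenyl]heptan-3-yl}-6-methoxyphenyl]ethanone (both C-1 epimers) | COc1cc(O[Si](C)(C)C(C)(C)C)c(c(O)c1C(C)=O)[C@H](CC(O)c1ccc(O[Si](C)(C)C(C)(C)C)cc1)C[C@H](O[Si](C)(C)C(C)(C)C)CCc1ccc(O[Si](C)(C)C(C)(C)C)cc1
F4 | step 8 | (3S,5R)-3-[3-acetyl-6-(TBSO)-2-hydroxy-4-methoxyphenyl]-5-(TBSO)-1,7-bis[4-(TBSO)phenyl]heptan-1-one | COc1cc(O[Si](C)(C)C(C)(C)C)c(c(O)c1C(C)=O)[C@H](CC(=O)c1ccc(O[Si](C)(C)C(C)(C)C)cc1)C[C@H](O[Si](C)(C)C(C)(C)C)CCc1ccc(O[Si](C)(C)C(C)(C)C)cc1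
F5 | step 8 | 1-[4-(TBSO)-2-hydroxy-3-{(1S,3R,5R)-5-(TBSO)-1-hydroxy-1,7-bis[4-(TBSO)phenyl]heptan-3-yl}-6-methoxyphenyl]ethanone | COc1cc(O[Si](C)(C)C(C)(C)C)c(c(O)c1C(C)=O)[C@H](C[C@H](O)c1ccc(O[Si](C)(C)C(C)(C)C)cc1)C[C@H](O[Si](C)(C)C(C)(C)C)CCc1ccc(O[Si](C)(C)C(C)(C)C)cc1
F6 | step 8 | 1-[(2R,4R)-5-(TBSO)-4-{(2R)-2-(TBSO)-4-[4-(TBSO)phenyl]butyl}-2-[4-(TBSO)phenyl]-7-methoxy-3,4-dihydro-2H-chromen-8-yl]ethanone | COc1cc(O[Si](C)(C)C(C)(C)C)c2c(c1C(C)=O)O[C@@H](c1ccc(O[Si](C)(C)C(C)(C)C)cc1)C[C@@H]2C[C@H](O[Si](C)(C)C(C)(C)C)CCc1ccc(O[Si](C)(C)C(C)(C)C)cc1
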